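## Retrosynthetic overview

1. Target 16 ← one-pot removal of the phenol TIPS ether and methyl ester from decalin 15.
2. Both rings and all five stereocentres of 15 ← one bromonium-initiated cation–olefin bicyclization of acyclic 14, terminated by an allylsilane. Ring A closes first (C4–C5), then ring B (C9–C10); loss of Me3Si gives the exocyclic C8=CH2.
3. The bromonium precursor 14 ← SN2 bromide opening of a Sharpless epoxide, which marks the correct internal alkene and fixes absolute configuration. The homoprenyl tail is added by triflate displacement with a prenyl cuprate.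
4. The Z-allylsilane and the Ar–CH2 bond ← one syn-carbocupration of a terminal alkyne with Me3SiCH2Cu, then benzylation with ArCH2Br 7.
5. Alkyne allylic alcohol 3 ← geranylacetone (alkyne formation, SeO2 oxidation); arene 7 ← methyl 4-hydroxy-3-methylbenzoate.

Assumption: the SMILES is read as the (3R,4R,5S,9R,10S) enantiomer in drimane numbering, i.e. (1R,4aS,5R,6R,8aS) in the naphthalene name. Acyclic intermediates use chain numbering C1 (ArCH2) to C15.

## Route

**Step 1**
Reactants: 1, geranylacetone [(5E)-6,10-dimethylundeca-5,9-dien-2-one]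
Product: 2, (5E)-6,10-dimethylundeca-5,9-dien-1-yne
Conditions: LDA (1.05 eq), THF, −78 °C; ClP(O)(OEt)2, −78 °C → rt; then LDA (2.3 eq), −78 °C → rt
Reagents that add atoms: none
Why: Negishi methyl ketone → terminal alkyne conversion (kinetic enol phosphate, then elimination); the 5E alkene is untouched.

**Step 2**
Reactants: 2
Product: 3, (2E,6E)-2,6-dimethylundeca-2,6-dien-10-yn-1-ol
Conditions: SeO2 (0.3 eq), t-BuOOH (3 eq), salicylic acid (cat.), CH2Cl2, 0 °C → rt; NaBH4/MeOH work-up to return any enal
Reagents that add atoms: SeO2, O=[Se]=O, with t-BuOOH, CC(C)(C)OO (one O)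
Why: Sharpless–Umbreit allylic oxidation (ene/[2,3] sequence) is selective for the E-methyl of the terminal trisubstituted alkene, giving the E-allylic alcohol needed for step 7.

**Step 3**
Reactants: 4, methyl 4-hydroxy-3-methylbenzoate
Product: 5, methyl 3-bromo-4-hydroxy-5-methylbenzoate
Conditions: Br2, AcOH, rt
Reagents that add atoms: bromine, BrBr
Why: electrophilic aromatic bromination; the only free position ortho/para to OH is C3.

**Step 4**
Reactants: 5
Product: 6, methyl 3-bromo-5-methyl-4-[(triisopropylsilyl)oxy]benzoate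
Conditions: TIPSOTf, 2,6-lutidine, CH2Cl2, 0 °C → rt
Reagents that add atoms: TIPSOTf, CC(C)[Si](C(C)C)(C(C)C)OS(=O)(=O)C(F)(F)F
Why: O-silylation; the bulky, non-nucleophilic TIPS ether survives organometallics and Lewis acid and cannot trap the C8 cation in step 11.

**Step 5**
Reactants: 6
Product: 7, methyl 3-bromo-5-(bromomethyl)-4-[(triisopropylsilyl)oxy]benzoate
Conditions: NBS, AIBN (cat.), PhCF3, 80 °C
Reagents that add atoms: NBS, O=C1CCC(=O)N1Br
Why: Wohl–Ziegler benzylic bromination of the only benzylic CH3.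

**Step 6**
Reactants: 3; 8, (trimethylsilyl)methylmagnesium chloride; 7
Product: 9, methyl 3-bromo-5-[(2Z,6E,10E)-12-hydroxy-7,11-dimethyl-3-[(trimethylsilyl)methyl]dodeca-2,6,10-trien-1-yl]-4-[(triisopropylsilyl)oxy]benzoate
Conditions: 8 + CuBr·SMe2 (2.2 eq each), Et2O/Me2S, −40 °C; add 3 (pre-treated with i-PrMgCl, 1.0 eq), −25 → 0 °C; then 7, P(OEt)3, DMPU, −25 °C → rt
Reagents that add atoms: 8, C[Si](C)(C)C[Mg]Cl (Me3SiCH2); the ArCH2 group comes from 7
Why: Normant syn-carbocupration puts Me3SiCH2 on the substituted alkyne carbon and Cu on the terminal carbon; stereoretentive benzylation of the vinylcopper then places CH2Ar cis to CH2SiMe3 (2Z). This geometry later sets C9.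

**Step 7**
Reactants: 9
Product: 10, methyl 3-bromo-5-[(2Z,6E)-9-[(2S,3S)-3-(hydroxymethyl)-3-methyloxiran-2-yl]-7-methyl-3-[(trimethylsilyl)methyl]nona-2,6-dien-1-yl]-4-[(triisopropylsilyl)oxy]benzoate
Conditions: Ti(OiPr)4 (10 mol %), L-(+)-DET (12 mol %), t-BuOOH, 4 Å MS, CH2Cl2, −20 °C
Reagents that add atoms: t-BuOOH, CC(C)(C)OO (one O)
Why: Sharpless asymmetric epoxidation touches only the allylic-alcohol alkene (C10=C11) among four alkenes; L-(+)-DET gives the (2S,3S)-epoxide, as for geraniol. These two centres become C3 and C4.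

**Step 8**
Reactants: 10; 11, prenylmagnesium chloride
Product: 12, methyl 3-bromo-5-[(2Z,6E)-7-methyl-9-[(2S,3S)-3-methyl-3-(4-methylpent-3-en-1-yl)oxiran-2-yl]-3-[(trimethylsilyl)methyl]nona-2,6-dien-1-yl]-4-[(triisopropylsilyl)oxy]benzoate
Conditions: Tf2O, 2,6-lutidine, CH2Cl2, −78 °C; then (prenyl)2CuMgCl [from 11 (4 eq) and CuBr·SMe2 (2 eq)], THF, −78 → −40 °C
Reagents that add atoms: none beyond 11, CC(C)=CC[Mg]Cl (prenyl group; the triflate oxygen is lost)
Why: SN2 displacement of the activated α-epoxy primary triflate by an allylic cuprate at its unsubstituted terminus; no free Grignard remains to attack the ester, and neither epoxide carbon is touched.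

**Step 9**
Reactants: 12
Product: 13, methyl 3-bromo-5-[(2Z,6E,10R,11S)-10-bromo-11-hydroxy-7,11,15-trimethyl-3-[(trimethylsilyl)methyl]hexadeca-2,6,14-trien-1-yl]-4-[(triisopropylsilyl)oxy]benzoate
Conditions: Li2NiBr4, THF, 0 °C → rt; pH 7 buffer
Reagents that add atoms: Li2NiBr4, [Li+].[Li+].Br[Ni-2](Br)(Br)Br (one Br)
Why: SN2 epoxide opening by soft bromide at the less substituted carbon with inversion gives the anti bromohydrin; this fixes the C–Br centre (future C3, R).

**Step 10**
Reactants: 13
Product: 14, methyl 3-bromo-5-[(2Z,6E,10R,11S)-10-bromo-7,11,15-trimethyl-11-(trifluoroacetoxy)-3-[(trimethylsilyl)methyl]hexadeca-2,6,14-trien-1-yl]-4-[(triisopropylsilyl)oxy]benzoate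
Conditions: (CF3CO)2O, pyridine, DMAP (cat.), CH2Cl2, 0 °C
Reagents that add atoms: TFAA, O=C(OC(=O)C(F)(F)F)C(F)(F)F
Why: O-acylation turns the tertiary OH into an ionizable leaving group without base strong enough to re-close the epoxide.

**Step 11**
Reactants: 14
Product: 15, methyl 3-bromo-5-{[(1R,4aS,5R,6R,8aS)-6-bromo-5,8a-dimethyl-2-methylidene-5-(4-methylpent-3-en-1-yl)decahydronaphthalen-1-yl]methyl}-4-[(triisopropylsilyl)oxy]benzoate
Conditions: Me2AlCl (3 eq), CH2Cl2 (2 mM), −78 → −40 °C; Et3N/MeOH quench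
Reagents that add atoms: none (CF3CO2– and Me3Si are lost)
Why: Lewis-acid ionization with neighbouring-bromine participation gives an enantiopure bromonium ion, which triggers a chair–chair cation–olefin bicyclization ended by allylsilane (Sakurai-type) desilylation to the exocyclic alkene. C3 is already fixed; anti attack of the 6E alkene sets C4 (axial Me, equatorial homoprenyl), the 6E alkene gives the trans ring fusion (C5, C10), and the 2Z allylsilane gives equatorial CH2Ar at C9.

**Step 12**
Reactants: 15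
Product: 16, callophycoic acid H, 3-bromo-5-{[(1R,4aS,5R,6R,8aS)-6-bromo-5,8a-dimethyl-2-methylidene-5-(4-methylpent-3-en-1-yl)decahydronaphthalen-1-yl]methyl}-4-hydroxybenzoic acid
Conditions: TBAF, THF, 0 °C; then LiOH·H2O, THF/MeOH/H2O, 40 °C (one pot); work-up at pH 4–5
Reagents that add atoms: LiOH, [Li+].[OH-] (carboxyl OH oxygen)
Why: fluoride desilylation and ester saponification. The equatorial neopentyl bromide has no anti-periplanar H and resists SN2, and avoiding strong acid prevents the phenol adding to the exocyclic alkene.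

## Compound list

1 | geranylacetone | CC(=O)CC/C=C(\C)CCC=C(C)C | starting material
2 | (5E)-6,10-dimethylundeca-5,9-dien-1-yne | C#CCC/C=C(\C)CCC=C(C)C | intermediate
3 | (2E,6E)-2,6-dimethylundeca-2,6-dien-10-yn-1-ol | C#CCC/C=C(\C)CC/C=C(\C)CO | intermediate
4 | methyl 4-hydroxy-3-methylbenzoate | COC(=O)c1ccc(O)c(C)c1 | starting material
5 | methyl 3-bromo-4-hydroxy-5-methylbenzoate | COC(=O)c1cc(C)c(O)c(Br)c1 | intermediate
6 | methyl 3-bromo-5-methyl-4-(TIPS-oxy)benzoate | COC(=O)c1cc(C)c(O[Si](C(C)C)(C(C)C)C(C)C)c(Br)c1 | intermediate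
7 | methyl 3-bromo-5-(bromomethyl)-4-(TIPS-oxy)benzoate | COC(=O)c1cc(CBr)c(O[Si](C(C)C)(C(C)C)C(C)C)c(Br)c1 | intermediate
8 | (trimethylsilyl)methylmagnesium chloride | C[Si](C)(C)C[Mg]Cl | starting material
9 | (2Z,6E,10E)-allylsilane allylic alcohol | COC(=O)c1cc(Br)c(O[Si](C(C)C)(C(C)C)C(C)C)c(C/C=C(C[Si](C)(C)C)/CC/C=C(\C)CC/C=C(\C)CO)c1 | intermediate
10 | (2S,3S)-epoxy alcohol | COC(=O)c1cc(Br)c(O[Si](C(C)C)(C(C)C)C(C)C)c(C/C=C(C[Si](C)(C)C)/CC/C=C(\C)CC[C@@H]2O[C@@]2(C)CO)c1 | intermediate
11 | prenylmagnesium chloride | CC(C)=CC[Mg]Cl | starting material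
12 | (2S,3S)-epoxide with homoprenyl tail | COC(=O)c1cc(Br)c(O[Si](C(C)C)(C(C)C)C(C)C)c(C/C=C(C[Si](C)(C)C)/CC/C=C(\C)CC[C@@H]2O[C@@]2(C)CCC=C(C)C)c1 | intermediate
13 | (10R,11S)-bromohydrin | COC(=O)c1cc(Br)c(O[Si](C(C)C)(C(C)C)C(C)C)c(C/C=C(C[Si](C)(C)C)/CC/C=C(\C)CC[C@@H](Br)[C@@](C)(O)CCC=C(C)C)c1 | intermediate
14 | (10R,11S)-bromo trifluoroacetate | COC(=O)c1cc(Br)c(O[Si](C(C)C)(C(C)C)C(C)C)c(C/C=C(C[Si](C)(C)C)/CC/C=C(\C)CC[C@@H](Br)[C@@](C)(OC(=O)C(F)(F)F)CCC=C(C)C)c1 | intermediate
15 | TIPS ether methyl ester of the target | C=C1CC[C@@H]2[C@@](C)(CCC=C(C)C)[C@H](Br)CC[C@@]2(C)[C@@H]1Cc1cc(C(=O)OC)cc(Br)c1O[Si](C(C)C)(C(C)C)C(C)C | intermediate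
16 | callophycoic acid H | C=C1CC[C@@H]2[C@@](C)(CCC=C(C)C)[C@H](Br)CC[C@@]2(C)[C@@H]1Cc1cc(C(=O)O)cc(Br)c1O | target

## Summary

Total steps: 12. Longest linear sequence: 10 (4 → 5 → 6 → 7 → 9 → 10 → 12 → 13 → 14 → 15 → 16); the terpenoid branch from geranylacetone is 9.

Three steps most likely to fail, with fallbacks:

- **Step 11 (bromonium bicyclization).** Risks are elimination or chloride capture, Br+ transfer to or attack by the C14=C15 prenyl alkene, and loss of C4 control through an open β-bromo cation. Fallback: use allyl cuprate in step 8 so the substrate carries only a poorly nucleophilic terminal vinyl group, run the cascade on that truncated substrate, and build the isopropylidene afterwards by cross-metathesis with 2-methyl-2-butene.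
- **Step 9 (bromide opening at the secondary carbon).** Risk is attack at the tertiary carbon or Lewis-acid rearrangement. Fallback: install bromine earlier on epoxy alcohol 10 by chelation-directed opening (Ti(OiPr)4, Et2NH·HBr), which delivers Br at the carbon distal to the CH2OH. Then tosylate the primary OH, close to the terminal 11,12-epoxide, and open it at C12 with the prenyl cuprate at −78 °C with a cold quench to reach 13.
- **Step 8 (prenyl cuprate on the hindered epoxy triflate).** Risks are γ-attack of the prenyl unit and slow SN2 next to the quaternary epoxide carbon. Fallback: take the tail from geraniol instead. Sharpless epoxidation of geraniol gives the C9–C15 epoxide with the prenyl group already present; join C8–C9 by alkylating a C8 allylic sulfone on the aryl/allylsilane fragment with the epoxygeranyl triflate, then desulfonylate.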